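Your vessel is closed and stirred at constant volume, and it holds electrophile, nucleophile and free base. I keep its books in shares of the nucleophile charge. In the new flask the limiting reagent of the step from electrophile and nucleophile is the electrophile, with 0.11 M charged, less than the 0.330 M of nucleophile, but the nucleophile is the stock whose uses I count.

- noon: electrophile 0.17 M; nucleophile 0.33 M; free base 0.033 M; run made earlier
- flask: electrophile 0.11 M; nucleophile 0.330 M; free base 0.0330 M; time 4.0 h

noon run (percent of the electrophile charged)

| time / min | electrophile / % | target / % |
|---|---|---|
| 6.00 | 57.1 | 33.4 |
| 12.0 | 44.4 | 40.5 |
| 30.0 | 30.9 | 48.6 |
| 80.0 | 23.0 | 51.5 |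

(standard deviation of a reading: 1 percentage point)

- what is said of target includes crystals
- crystals is a solid; its amount is given per volume of the solution
- candidate steps: electrophile + nucleophile -> acid set free + target; nucleophile + acid set free <-> protonated nucleophile; acid set free + free base <-> salt of the base; crystals <-> target; 2 nucleophile -> self-condensation product; nucleophile + target -> over-reaction product
- the earlier runs do not show how much of nucleophile is bound; that part of a forecast is a guess

* part of the electrophile that has reacted at 4.0 h
* share of the unused nucleophile that is free and not bound as protonated nucleophile, at 4.0 h

Open the ledger on the noon run at its last reading, since its electrophile falls only from 30.9% to 23.0% between 30.0 min and 80.0 min. Each reacted electrophile takes one nucleophile and sets one acid free. I guess that acid beyond the free base sits on a second nucleophile. The percentage missing from electrophile plus target I read as over-reaction, which costs one nucleophile each.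

Added to electrophile: 39.7%
Bound by acid: 29.7%
Over-reaction: 13.1%
Remainder, read as self-condensation plus anything still free: 17.5%

The new flask has the same nucleophile charge, so I carry that remainder over and suppose its electrophile reacts completely.

Added: 33.3%
Bound: 23.3%
Remainder as at noon: 17.5%
Spare share: 25.8%

The spare share is what the charge has over after these three entries. It is less than the 33.3% that over-reaction could claim from the target. So I commit to electrophile reacting past the noon 77.0%, and to bound nucleophile outweighing free.

The forecast says 98% and 48%, holding that “Bound nucleophile is about 0.077 M if binding is strong”; the flask gives 93.2% and 3.75%.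

    electrophile + nucleophile → acid set free + target (k = 0.00621 L mol⁻¹ s⁻¹)
    nucleophile + acid set free ⇌ protonated nucleophile, settled at all times (K = 9700 L mol⁻¹)
    acid set free + free base ⇌ salt of the base, settled at all times (K = 2.64 × 10⁶ L mol⁻¹)
    crystals ⇌ target, rate k4*(cs4 - [target]) while solid is left; crystals form when [target] > cs4 (solubility = 20.0 mM, k = 0.00490 s⁻¹)
    2 nucleophile → self-condensation product (k = 9.14 × 10⁻⁴ L mol⁻¹ s⁻¹)
    nucleophile + target → over-reaction product (k = 0.00716 L mol⁻¹ s⁻¹)

At 4.00 h the flask holds 0.790% of its nucleophile free, against 0.0669 M of protonated nucleophile. Its spare share equals 77.5% of the electrophile charge, and over-reaction product stands at 59.9%. A neighbour flask with 0.066 M of electrophile has a spare share of 52.5%, more than its electrophile's 20.0%. There over-reaction product reaches 96.2%, and the free share is 36.5%.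

All runs were generated by integration with made-up constants; the scatter is artificial.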